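**Remark on the chemistry.** The target has no stereocentre and no stereogenic double bond. Compound 1, the C-acetyl derivative of phloroglucinol, is taken as a purchased starting material. The bridged adduct 23 is racemic and is drawn as one enantiomer.

## Analysis of the target

The target is a flavonol, a 2-aryl-3-hydroxy-4H-chromen-4-one. Ring A is a phloroglucinol unit with free hydroxyls at C5 and C7 and a 2-methylbut-3-en-2-yl ("reverse prenyl") group on C8. Ring C carries the C3 hydroxyl and the C4 carbonyl. Ring B is a 1,2-diol (O3′, O4′) with a 3-methylbut-2-enyl group on C5′. No configuration has to be set; the only stereogenic atoms in the route are the two bridgeheads of a transient cycloadduct, which are lost on aromatisation. The sensitive features are five acidic hydroxyls, an oxidisable ortho-dihydroxybenzene and 3-hydroxypyranone, and two alkenes that sit next to a hydroxyl (prenyl beside O4′, reverse prenyl beside O7) and close to a chroman or a dihydrobenzofuran in strong acid. Two placements make the synthesis hard. The tertiary allyl group must sit on C8 and not on C6. The prenyl group must sit on C5′ next to two contiguous oxygens, a pattern that direct prenylation of an ortho-dihydroxybenzene delivers poorly. The strategy rests on ring B: C3′(O)–C4′(O)–C5′(prenyl) with C2′ and C6′ unsubstituted is the substitution pattern of a 3-oxygenated 4-alkylfuran, whose ring oxygen becomes O3′.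

## Retrosynthetic reasoning

**26 to 24.** Three O–CH2 acetal bonds (O3, O5, O7) and one O–Si bond (O4′) are cut, leading through 25 back to 24, in which O3′ is already free. Acetals are used on rings A and C because they survive bases, organometallic reagents, fluoride and heat, and leave in dilute acid that the two alkenes tolerate. The silyl ether on O4′ follows from the way ring B is made. The forward steps must free the oxygens without closing a ring onto either alkene, so fluoride comes first and acid last.

**24 to 15 and 22.** The C2′–C3′ and C1′–C6′ bonds are cut, with O3′ imagined as a bridge between C3′ and C6′ (adduct 23). This gives the chromone 15, which carries a two-carbon alkyne on C2, and the furan 22. Cutting the C2–C1′ bond instead would require a finished 5-prenylated ring B. Cutting through ring B takes O3′, O4′ and the prenyl group from a furan in which their order is fixed by construction. One step then builds ring B, places its three substituents and joins the two halves. The forward reaction has to add in one orientation (furan carbon next to the silyloxy carbon onto the terminal alkyne carbon) and open the oxygen bridge on the C6′ side.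

**15 to 10.** The C2–C(sp) bond is cut to the vinyl iodide 12 and the alkyne 13, with 14 as the silylated coupling product. The C2–I bond of 12 goes back to the C2–H bond of 10. This is the only C–H on the pyranone and it is acidified by O1, the carbonyl and the C3 oxygen, so the two-carbon unit can be added late to a complete ring A/C core.

**10 to 8.** O1–C2 and C2–C3 are cut. C2 is a one-carbon unit at the formate oxidation level, joined to the ketone α-carbon of 8 and then attacked by the phenol. Because 8 already holds the C3 oxygen, the pyranone never has to be oxidised.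

**8 to 5.** The C–O bond α to the ketone is cut, through alcohol 7, back to the methyl ketone 5. The forward step is an enolate oxidation that must prefer the enol double bond to the side-chain alkene.

**5 to 1 and 2.** The bond between the ring and the quaternary carbon is cut by a [3,3] shift, which leads from triol 4 to the aryl prenyl ether 3. The ether sits on the oxygen para to the acetyl group, so the para position is blocked and the two ortho positions are equivalent; only one rearranged phenol can form. The three hydroxyls of 4 are then told apart by their surroundings. The one between the acetyl group and the tertiary group is buried and hydrogen-bonded, and it is the one that must stay free to become O1. This puts the side chain on C8. Ether 3 comes from 1 and 2 by alkylation of the most acidic, non-chelated hydroxyl.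

**22 to 16 and 2.** The O–Si bond is cut to the furanone 21, whose C–O bond goes back to the C–Br bond of 18, and the prenyl C–C bond goes back to 16 and 2. The two bromines of 16 mark the adjacent β-positions and are exchanged one at a time.

## Alternatives that were turned down

**Alternative 1:** The bonds from the quaternary carbon to its methyl and vinyl groups are cut, so that this carbon is the former carbonyl carbon of an acetyl group. In the forward sense the ortho-carbonate ketone A2 (two steps from 1) would take up a methyl Grignard reagent. The tertiary alkoxide would pull the carbonate over from the phenol oxygen and expel it to give an ortho-quinone methide, and a vinyl Grignard reagent would add to the exocyclic carbon to give phenol A1.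
- For it: the position of the side chain is fixed by the position of the acetyl group, nothing is heated, and the hydroxyl that must become O1 is the only free one. On these points it is stronger than steps 1–3 of the chosen route, which need a rearrangement at 190 °C and a sterically controlled protection.
- Against it: a quinone methide with two methyl groups on the exocyclic carbon and a flanking alkoxy group can lose a proton to the basic Grignard reagent and end as an isopropenyl phenol. The key step also consumes the acetyl group, so A1 must be acylated again, ortho to the hydroxyl only, before ring C can be built. Ring B is not addressed.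
- Comparison: it solves the easier half. The chosen strategy keeps the acetyl carbons as C4 and C3 and spends its key step on the ring B pattern. A route through A1 would be longer by the re-acylation and by a separate synthesis of a 5-prenylated ring B unit.

**Alternative 2:** Ring A is cut at C8–C8a and C6–C7. In the forward sense the cyclobutenone A4 would open on heating to a vinylketene, add to the siloxyalkyne A5, and pass through a second ring opening and a six-electron closure to the phenol A3.
- For it: A3 carries the tertiary group and three differently masked oxygens (free, silyl, silylethyl) with no selectivity question at all. On that point it is stronger than the chosen route, which relies on steric differentiation in step 3.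
- Against it: it builds a benzene ring that compound 1 supplies ready-made. A5 needs a quaternary propargylic centre and an ynol silyl ether, and the tertiary substituent on the alkyne should slow the ketene addition. After A3, acylation at C4a, ring C and the whole of ring B are still to come.
- Comparison: the chosen strategy uses its ring-forming step where no cheap arene offers the pattern (ring B) and buys ring A. In step count the benzannulation route is clearly longer.

**Alternative 3:** O1–C8a and C4a–C4 are cut. In the forward sense a fluoride source would release the aryne from the silyl triflate A7. The carboxylate of acid A8 would add to it, and the aryl anion would attack the ester carbonyl, giving the ortho-hydroxy ketone A6, which already holds the C3 oxygen and all carbons of the target.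
- For it: it is the most convergent of the four plans, and on convergence it is stronger than the chosen route, whose ring A sequence is linear.
- Against it: the oxygen must add to the aryne carbon next to the tertiary group. The flanking alkoxy group directs it there electronically, but that carbon is the most hindered position of the ring. A7 is a hexasubstituted benzene that is long to make, and an aryne next to allylic C–H bonds can be lost in ene reactions. A8 needs the 5-prenylated ring B unit that is awkward to make. A6 still has to be closed and dehydrogenated to the pyranone.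
- Comparison: the chosen strategy has simpler partners (a chromone made from 1 and a furan made from 16), and the ring B pattern follows from the furan instead of being a precondition.

Key step: step 13

## Route

Step 1
Reactants: 1 1-(2,4,6-trihydroxyphenyl)ethanone; 2 1-bromo-3-methylbut-2-ene (prenyl bromide)
Product: 3 1-[2,6-dihydroxy-4-(3-methylbut-2-enyloxy)phenyl]ethanone
Conditions: K2CO3 (1.05 equiv), 2 (1.0 equiv), acetone, reflux
Reagents that add atoms: none
Why: Williamson ether synthesis; the hydroxyl para to the acetyl group is the most acidic and is not hydrogen-bonded to the carbonyl, so one equivalent of base and halide should alkylate it first, and C-alkylated or dialkylated material is removed by chromatography.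

Step 2
Reactants: 3 1-[2,6-dihydroxy-4-(3-methylbut-2-enyloxy)phenyl]ethanone
Product: 4 1-[2,4,6-trihydroxy-3-(2-methylbut-3-en-2-yl)phenyl]ethanone
Conditions: PhNEt2, 190 °C, Ar, sealed tube
Reagents that add atoms: none
Why: Aromatic Claisen rearrangement; the [3,3] shift delivers the allyl unit with inversion to an ortho carbon and so gives the tertiary group. Both ortho positions are equivalent and the para position carries the acetyl group, so a single phenol should result, and the amine solvent suppresses acid-catalysed ring closure onto the new alkene.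

Step 3
Reactants: 4 1-[2,4,6-trihydroxy-3-(2-methylbut-3-en-2-yl)phenyl]ethanone
Product: 5 1-[2-hydroxy-4,6-bis(methoxymethoxy)-3-(2-methylbut-3-en-2-yl)phenyl]ethanone
Conditions: MOMCl (2.2 equiv), i-Pr2NEt, CH2Cl2, 0 °C to rt
Reagents that add atoms: chloromethyl methyl ether, COCCl
Why: Selective acetal protection; the hydroxyl between the acetyl and the tertiary alkyl group is shielded on both sides and held in a hydrogen bond, so only the other two phenols should react. The phenol left free is the one that becomes O1, which fixes the side chain at C8.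

Step 4
Reactants: 5 1-[2-hydroxy-4,6-bis(methoxymethoxy)-3-(2-methylbut-3-en-2-yl)phenyl]ethanone
Product: 7 2-hydroxy-1-[2-hydroxy-4,6-bis(methoxymethoxy)-3-(2-methylbut-3-en-2-yl)phenyl]ethanone, via bis(trimethylsilyl) enol ether 6 (not isolated)
Conditions: LiN(SiMe3)2 (2.5 equiv), Me3SiCl, THF, −78 to 0 °C; mCPBA, NaHCO3, CH2Cl2, −20 °C; aq. citric acid, MeOH
Reagents that add atoms: 3-chloroperbenzoic acid, OOC(=O)c1cccc(Cl)c1; chlorotrimethylsilane, C[Si](C)(C)Cl (silicon in 6 only)
Why: Rubottom oxidation; phenol and methyl ketone are silylated together, the peracid epoxidises the electron-rich silyl enol ether much faster than the hindered monosubstituted alkene, and silyl migration with mild hydrolysis gives the α-hydroxy ketone.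

Step 5
Reactants: 7 2-hydroxy-1-[2-hydroxy-4,6-bis(methoxymethoxy)-3-(2-methylbut-3-en-2-yl)phenyl]ethanone
Product: 8 1-[2-hydroxy-4,6-bis(methoxymethoxy)-3-(2-methylbut-3-en-2-yl)phenyl]-2-(methoxymethoxy)ethanone
Conditions: MOMCl (1.2 equiv), i-Pr2NEt, CH2Cl2, 0 °C
Reagents that add atoms: chloromethyl methyl ether, COCCl
Why: Acetal protection of the primary alcohol; the chelated, hindered phenol stays free for the same reason as in step 3.

Step 6
Reactants: 8 1-[2-hydroxy-4,6-bis(methoxymethoxy)-3-(2-methylbut-3-en-2-yl)phenyl]-2-(methoxymethoxy)ethanone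
Product: 10 3,5,7-tris(methoxymethoxy)-8-(2-methylbut-3-en-2-yl)-4H-chromen-4-one, via α-alkoxy enaminone 9 (not isolated)
Conditions: Me2NCH(OMe)2, toluene, 90 °C; then AcOH, 60 °C
Reagents that add atoms: N,N-dimethylformamide dimethyl acetal, COC(OC)N(C)C
Why: Enaminone formation with an amide acetal, then conjugate addition of the phenol and loss of dimethylamine (6-endo addition–elimination), is a standard route to 2-unsubstituted chromones. The α-alkoxy group is carried through as the C3 substituent.

Step 7
Reactants: 10 3,5,7-tris(methoxymethoxy)-8-(2-methylbut-3-en-2-yl)-4H-chromen-4-one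
Product: 12 2-iodo-3,5,7-tris(methoxymethoxy)-8-(2-methylbut-3-en-2-yl)-4H-chromen-4-one, via 2-chromonylzinc chloride 11 (not isolated)
Conditions: TMPZnCl·LiCl (1.3 equiv), THF, 25 °C; I2, 0 °C
Reagents that add atoms: iodine, II; 2,2,6,6-tetramethylpiperidinylzinc chloride–lithium chloride, CC1(C)CCCC(C)(C)N1[Zn]Cl.[Li+].[Cl-] (zinc and chlorine in 11 only)
Why: Zincation of a chromone at C2 with a hindered zinc amide, then iodolysis; C2–H is the only C–H on the pyranone and is acidified by O1, the carbonyl and the C3 alkoxy group, and the mild base should leave the acetals and the arene C6–H alone.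

Step 8
Reactants: 12 2-iodo-3,5,7-tris(methoxymethoxy)-8-(2-methylbut-3-en-2-yl)-4H-chromen-4-one; 13 ethynyltrimethylsilane
Product: 14 3,5,7-tris(methoxymethoxy)-8-(2-methylbut-3-en-2-yl)-2-[(trimethylsilyl)ethynyl]-4H-chromen-4-one
Conditions: PdCl2(PPh3)2 (3 mol %), CuI (5 mol %), Et3N, THF, 25 °C
Reagents that add atoms: none
Why: Sonogashira coupling; the β-iodo enone adds readily to zerovalent palladium, and a tertiary amine is used so that no nucleophile adds to the product.

Step 9
Reactants: 14 3,5,7-tris(methoxymethoxy)-8-(2-methylbut-3-en-2-yl)-2-[(trimethylsilyl)ethynyl]-4H-chromen-4-one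
Product: 15 2-ethynyl-3,5,7-tris(methoxymethoxy)-8-(2-methylbut-3-en-2-yl)-4H-chromen-4-one
Conditions: Bu4NF (1.1 equiv), AcOH (1.5 equiv), THF, −20 °C
Reagents that add atoms: none
Why: Fluoride cleavage of the C(sp)–Si bond; acetic acid protonates the acetylide at once, so the electrophilic enyne is not exposed to base or alkoxide.

Step 10
Reactants: 16 3,4-dibromofuran; 2 1-bromo-3-methylbut-2-ene
Product: 18 3-bromo-4-(3-methylbut-2-enyl)furan, via 4-bromo-3-furyllithium 17 (not isolated)
Conditions: n-BuLi (1.0 equiv), Et2O, −78 °C; CuBr·SMe2; 2, −78 to −20 °C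
Reagents that add atoms: n-butyllithium, [Li]CCCC (lithium in 17 only)
Why: Bromine–lithium exchange on one of two equivalent C–Br bonds at a temperature where the 3-furyllithium does not isomerise, then transmetalation to copper and allylic substitution at the unsubstituted end of the allyl bromide, as is usual for arylcopper reagents.

Step 11
Reactants: 18 3-bromo-4-(3-methylbut-2-enyl)furan
Product: 21 4-(3-methylbut-2-enyl)furan-3(2H)-one, via 4-prenyl-3-furyllithium 19 (not isolated), via lithium furyl(trimethoxy)borate 20 (not isolated)
Conditions: n-BuLi, Et2O, −78 °C; B(OMe)3, −78 to 0 °C; AcOH, 30% H2O2, 0 °C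
Reagents that add atoms: hydrogen peroxide, OO; trimethyl borate, COB(OC)OC (boron in 20 only); n-butyllithium, [Li]CCCC (lithium in 19 only)
Why: Bromine–lithium exchange, borylation and oxidative 1,2-shift from boron to oxygen (peroxide hydroxylation of an aryl boronate under weakly acidic conditions); the 3-hydroxyfuran appears as its keto tautomer and is used at once.

Step 12
Reactants: 21 4-(3-methylbut-2-enyl)furan-3(2H)-one
Product: 22 triisopropyl{[4-(3-methylbut-2-enyl)furan-3-yl]oxy}silane
Conditions: i-Pr3SiOTf (1.1 equiv), Et3N, CH2Cl2, 0 °C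
Reagents that add atoms: triisopropylsilyl trifluoromethanesulfonate, CC(C)[Si](OS(=O)(=O)C(F)(F)F)(C(C)C)C(C)C
Why: O-Silylation of a furan-3(2H)-one with a silyl triflate and amine; enolisation is driven by formation of the aromatic furan, and the bulky silyl group gives an enol ether that can be handled.

Step 13
Reactants: 15 2-ethynyl-3,5,7-tris(methoxymethoxy)-8-(2-methylbut-3-en-2-yl)-4H-chromen-4-one; 22 triisopropyl{[4-(3-methylbut-2-enyl)furan-3-yl]oxy}silane
Product: 24 2-[3-hydroxy-5-(3-methylbut-2-enyl)-4-(triisopropylsilyloxy)phenyl]-3,5,7-tris(methoxymethoxy)-8-(2-methylbut-3-en-2-yl)-4H-chromen-4-one, via 7-oxanorbornadiene adduct 23 (not isolated)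
Conditions: 22 (2 equiv), toluene, 80 °C, sealed tube, Ar
Reagents that add atoms: none
Why: Proposed new method: a 3-silyloxyfuran has not been added to an alkyne activated only through a chromone, but the closest known reaction type, the Diels–Alder addition of 3-alkoxy- and 3-silyloxyfurans to alkynoates and ynones with opening of the 7-oxanorbornadiene to a phenol, rests on the same polarity. The ethynyl group of 15 is a vinylogous ynone (C4=O, C3=C2, C≡C), so its terminal carbon is the electrophilic end, while the furan carbon between the ring oxygen and the silyloxy carbon carries the largest HOMO coefficient; their union forms C2′–C3′, and the other furan α-carbon bonds to the internal alkyne carbon to form C1′–C6′, so ring B is closed by a [4+2] cycloaddition that may be asynchronous or pass through a silyloxy-stabilised oxocarbenium ion. In adduct 23 the silyl enol ether pushes through C5′ into the C6′–O bond, which ionises, and loss of the C3′ proton gives the benzene ring; this makes an otherwise reversible addition irreversible. The furan oxygen ends as the free 3′-hydroxyl, the silyloxy group as O4′, and the prenyl group is on C5′ from the start. The two bridgeheads of 23 are the only stereocentres formed; the bridge fixes their relative geometry, they arise as a racemate and are erased on aromatisation, so no stereocontrol is needed. The step needs one orientation of addition and one direction of bridge opening, and both are set by the silyloxy donor on the furan matched with the chromone acceptor on the alkyne; a shift of the silyl group between O3′ and O4′ would not matter, since both are freed later.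

Step 14
Reactants: 24 2-[3-hydroxy-5-(3-methylbut-2-enyl)-4-(triisopropylsilyloxy)phenyl]-3,5,7-tris(methoxymethoxy)-8-(2-methylbut-3-en-2-yl)-4H-chromen-4-one
Product: 25 2-[3,4-dihydroxy-5-(3-methylbut-2-enyl)phenyl]-3,5,7-tris(methoxymethoxy)-8-(2-methylbut-3-en-2-yl)-4H-chromen-4-one
Conditions: Bu4NF (1.1 equiv), AcOH (1.1 equiv), THF, 0 °C, Ar
Reagents that add atoms: none
Why: Fluoride cleavage of an aryl silyl ether; the acetals are inert, and acetic acid keeps the ortho-dihydroxybenzene protonated so that it is not oxidised as its anion.

Step 15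
Reactants: 25 2-[3,4-dihydroxy-5-(3-methylbut-2-enyl)phenyl]-3,5,7-tris(methoxymethoxy)-8-(2-methylbut-3-en-2-yl)-4H-chromen-4-one
Product: 26 2-[3,4-dihydroxy-5-(3-methylbut-2-enyl)phenyl]-3,5,7-trihydroxy-8-(2-methylbut-3-en-2-yl)-4H-chromen-4-one
Conditions: 3 M aq. HCl, MeOH, 45 °C, Ar
Reagents that add atoms: none
Why: Acid-catalysed transfer of the three methoxymethyl groups to methanol, the usual way to free phenols in prenylated flavonoids; the peri C5 ether should go first, and the reaction is stopped as soon as the C7 and C3 ethers are gone, before either alkene is protonated.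

## Compound list

1 | 1-(2,4,6-trihydroxyphenyl)ethanone | CC(=O)c1c(O)cc(O)cc1O | starting material
2 | 1-bromo-3-methylbut-2-ene | CC(C)=CCBr | starting material
3 | 1-[2,6-dihydroxy-4-(3-methylbut-2-enyloxy)phenyl]ethanone | CC(=O)c1c(O)cc(OCC=C(C)C)cc1O | intermediate
4 | 1-[2,4,6-trihydroxy-3-(2-methylbut-3-en-2-yl)phenyl]ethanone | CC(=O)c1c(O)cc(O)c(C(C)(C)C=C)c1O | intermediate
5 | 1-[2-hydroxy-4,6-bis(methoxymethoxy)-3-(2-methylbut-3-en-2-yl)phenyl]ethanone | CC(=O)c1c(OCOC)cc(OCOC)c(C(C)(C)C=C)c1O | intermediate
6 | trimethyl{1-[4,6-bis(methoxymethoxy)-3-(2-methylbut-3-en-2-yl)-2-(trimethylsilyloxy)phenyl]ethenyloxy}silane | C=C(O[Si](C)(C)C)c1c(OCOC)cc(OCOC)c(C(C)(C)C=C)c1O[Si](C)(C)C | intermediate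
7 | 2-hydroxy-1-[2-hydroxy-4,6-bis(methoxymethoxy)-3-(2-methylbut-3-en-2-yl)phenyl]ethanone | OCC(=O)c1c(OCOC)cc(OCOC)c(C(C)(C)C=C)c1O | intermediate
8 | 1-[2-hydroxy-4,6-bis(methoxymethoxy)-3-(2-methylbut-3-en-2-yl)phenyl]-2-(methoxymethoxy)ethanone | COCOCC(=O)c1c(OCOC)cc(OCOC)c(C(C)(C)C=C)c1O | intermediate
9 | (Z)-3-(dimethylamino)-1-[2-hydroxy-4,6-bis(methoxymethoxy)-3-(2-methylbut-3-en-2-yl)phenyl]-2-(methoxymethoxy)prop-2-en-1-one | CN(C)/C=C(\OCOC)C(=O)c1c(OCOC)cc(OCOC)c(C(C)(C)C=C)c1O | intermediate
10 | 3,5,7-tris(methoxymethoxy)-8-(2-methylbut-3-en-2-yl)-4H-chromen-4-one | C=CC(C)(C)c1c(OCOC)cc(OCOC)c2c(=O)c(OCOC)coc12 | intermediate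
11 | chloro[3,5,7-tris(methoxymethoxy)-8-(2-methylbut-3-en-2-yl)-4-oxo-4H-chromen-2-yl]zinc | C=CC(C)(C)c1c(OCOC)cc(OCOC)c2c(=O)c(OCOC)c([Zn]Cl)oc12 | intermediate
12 | 2-iodo-3,5,7-tris(methoxymethoxy)-8-(2-methylbut-3-en-2-yl)-4H-chromen-4-one | C=CC(C)(C)c1c(OCOC)cc(OCOC)c2c(=O)c(OCOC)c(I)oc12 | intermediate
13 | ethynyltrimethylsilane | C#C[Si](C)(C)C | starting material
14 | 3,5,7-tris(methoxymethoxy)-8-(2-methylbut-3-en-2-yl)-2-[(trimethylsilyl)ethynyl]-4H-chromen-4-one | C=CC(C)(C)c1c(OCOC)cc(OCOC)c2c(=O)c(OCOC)c(C#C[Si](C)(C)C)oc12 | intermediate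
15 | 2-ethynyl-3,5,7-tris(methoxymethoxy)-8-(2-methylbut-3-en-2-yl)-4H-chromen-4-one | C#Cc1oc2c(C(C)(C)C=C)c(OCOC)cc(OCOC)c2c(=O)c1OCOC | intermediate
16 | 3,4-dibromofuran | Brc1cocc1Br | starting material
17 | (4-bromofuran-3-yl)lithium | [Li]c1cocc1Br | intermediate
18 | 3-bromo-4-(3-methylbut-2-enyl)furan | CC(C)=CCc1cocc1Br | intermediate
19 | [4-(3-methylbut-2-enyl)furan-3-yl]lithium | [Li]c1cocc1CC=C(C)C | intermediate
20 | lithium trimethoxy[4-(3-methylbut-2-enyl)furan-3-yl]borate | [Li+].CO[B-](OC)(OC)c1cocc1CC=C(C)C | intermediate
21 | 4-(3-methylbut-2-enyl)furan-3(2H)-one | CC(C)=CCC1=COCC1=O | intermediate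
22 | triisopropyl{[4-(3-methylbut-2-enyl)furan-3-yl]oxy}silane | CC(C)=CCc1cocc1O[Si](C(C)C)(C(C)C)C(C)C | intermediate
23 | 2-[6-(3-methylbut-2-enyl)-5-(triisopropylsilyloxy)-7-oxabicyclo[2.2.1]hepta-2,5-dien-2-yl]-3,5,7-tris(methoxymethoxy)-8-(2-methylbut-3-en-2-yl)-4H-chromen-4-one (racemic, one enantiomer drawn) | C=CC(C)(C)c1c(OCOC)cc(OCOC)c2c(=O)c(OCOC)c(C3=C[C@H]4O[C@@H]3C(CC=C(C)C)=C4O[Si](C(C)C)(C(C)C)C(C)C)oc12 | intermediate
24 | 2-[3-hydroxy-5-(3-methylbut-2-enyl)-4-(triisopropylsilyloxy)phenyl]-3,5,7-tris(methoxymethoxy)-8-(2-methylbut-3-en-2-yl)-4H-chromen-4-one | C=CC(C)(C)c1c(OCOC)cc(OCOC)c2c(=O)c(OCOC)c(-c3cc(O)c(O[Si](C(C)C)(C(C)C)C(C)C)c(CC=C(C)C)c3)oc12 | intermediate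
25 | 2-[3,4-dihydroxy-5-(3-methylbut-2-enyl)phenyl]-3,5,7-tris(methoxymethoxy)-8-(2-methylbut-3-en-2-yl)-4H-chromen-4-one | C=CC(C)(C)c1c(OCOC)cc(OCOC)c2c(=O)c(OCOC)c(-c3cc(O)c(O)c(CC=C(C)C)c3)oc12 | intermediate
26 | 2-[3,4-dihydroxy-5-(3-methylbut-2-enyl)phenyl]-3,5,7-trihydroxy-8-(2-methylbut-3-en-2-yl)-4H-chromen-4-one | C=CC(C)(C)c1c(O)cc(O)c2c(=O)c(O)c(-c3cc(O)c(O)c(CC=C(C)C)c3)oc12 | target

## Step count and least certain steps

Total: 15 steps. Longest linear sequence: 12 steps (steps 1–9 and 13–15, from 1); the furan branch is steps 10–12.

**Step 13 (key step, proposed new method).** The cycloaddition may be too slow, or may stop after the first bond as a conjugate addition of the furan α-carbon to the alkyne without ring closure. The reason is that an alkyne activated only through the pyranone is a weaker dienophile than an alkynoate, and the C3 alkoxy group raises its acceptor orbital further. Cycloreversion before the bridge opens and thermal loss of the silyloxyfuran are further ways to lose material.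
Fallback (known chemistry), from 12 back to 26: ring B is brought in complete. Catechol is protected with MOMCl and i-Pr2NEt in CH2Cl2 to give 1,2-bis(methoxymethoxy)benzene F1. Ortho-lithiation of F1 with n-BuLi in THF at 0 °C and copper-mediated alkylation with 2 give 1,2-bis(methoxymethoxy)-3-(3-methylbut-2-enyl)benzene F2. Iridium-catalysed C–H borylation of F2 ([Ir(OMe)(cod)]2, 4,4′-di-tert-butyl-2,2′-bipyridine, B2pin2) goes to the only ring position without an ortho substituent and gives 2-[3,4-bis(methoxymethoxy)-5-(3-methylbut-2-enyl)phenyl]-4,4,5,5-tetramethyl-1,3,2-dioxaborolane F3. Suzuki–Miyaura coupling of F3 with iodide 12 (Pd(dppf)Cl2, K3PO4, dioxane–water) gives 2-[3,4-bis(methoxymethoxy)-5-(3-methylbut-2-enyl)phenyl]-3,5,7-tris(methoxymethoxy)-8-(2-methylbut-3-en-2-yl)-4H-chromen-4-one F4. The acid treatment of step 15, applied to F4, removes all five acetals and gives 26.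

**Step 2.** The rearrangement may be followed by addition of a flanking hydroxyl to the new vinyl group (ring closure to a dihydrobenzofuran) or by loss of the allyl group through ionisation, because the product is an electron-rich triol held at high temperature.
Fallback, from 3 back to 4: the rearrangement is run with a silylating trap. Heating 3 with N,O-bis(trimethylsilyl)acetamide in PhNEt2 first gives 1-[4-(3-methylbut-2-enyloxy)-2,6-bis(trimethylsilyloxy)phenyl]ethanone F5. On further heating F5 rearranges, and the phenol that is released is silylated as it forms, giving 1-[3-(2-methylbut-3-en-2-yl)-2,4,6-tris(trimethylsilyloxy)phenyl]ethanone F6. Methanolysis of F6 returns 4.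

**Step 7.** Metalation may be incomplete, or the amide base may add to the pyranone and open it, because the ring is a vinylogous ester that also carries three Lewis-basic acetals.
Fallback, from 8 back to 15: the C2 substituent is built in when ring C is closed. Claisen condensation of 8 with diethyl oxalate (NaOEt, EtOH) and cyclodehydration (AcOH, 60 °C) give ethyl 3,5,7-tris(methoxymethoxy)-8-(2-methylbut-3-en-2-yl)-4-oxo-4H-chromene-2-carboxylate F7. NaBH4 in MeOH–THF reduces the activated ester of F7 to 2-(hydroxymethyl)-3,5,7-tris(methoxymethoxy)-8-(2-methylbut-3-en-2-yl)-4H-chromen-4-one F8. MnO2 oxidises F8 to 3,5,7-tris(methoxymethoxy)-8-(2-methylbut-3-en-2-yl)-4-oxo-4H-chromene-2-carbaldehyde F9. (Trimethylsilyl)diazomethane, lithiated with LiN(i-Pr)2, converts F9 at −78 °C into 15 (Colvin homologation).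

**Step 11.** The furanone has a free CH2 next to the carbonyl and may condense with itself or be oxidised further during the peroxide work-up.
Fallback, from 18 back to 22: the free furanone is avoided. Furyllithium 19, made as in step 11, is oxidised in the same flask with LiOOt-Bu to lithium 4-(3-methylbut-2-enyl)furan-3-olate F10. Without isolation F10 is silylated at oxygen with i-Pr3SiOTf at −78 °C to give 22.

**Step 15.** Protonation of an alkene may compete with acetal cleavage, with ring closure of the prenyl group onto O4′ or of the tertiary allyl group onto O7. The hindered C7 acetal is slow to leave and may force longer exposure to acid.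
Fallback, from 24 back to 26: the acetals are exchanged for silyl groups without protic acid. Me3SiOTf with 2,2′-bipyridyl in CH2Cl2 at 0 °C converts the three aryl and enol methoxymethyl ethers and the free phenol of 24 into 2-[5-(3-methylbut-2-enyl)-4-(triisopropylsilyloxy)-3-(trimethylsilyloxy)phenyl]-8-(2-methylbut-3-en-2-yl)-3,5,7-tris(trimethylsilyloxy)-4H-chromen-4-one F11. One buffered fluoride treatment of F11 (Bu4NF, AcOH, THF) then removes all silyl groups and gives 26.

## Further compounds

F1 | step 13 | 1,2-bis(methoxymethoxy)benzene | COCOc1ccccc1OCOC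
F2 | step 13 | 1,2-bis(methoxymethoxy)-3-(3-methylbut-2-enyl)benzene | CC(C)=CCc1cccc(OCOC)c1OCOC
F3 | step 13 | 2-[3,4-bis(methoxymethoxy)-5-(3-methylbut-2-enyl)phenyl]-4,4,5,5-tetramethyl-1,3,2-dioxaborolane | CC(C)=CCc1cc(B2OC(C)(C)C(C)(C)O2)cc(OCOC)c1OCOC
F4 | step 13 | 2-[3,4-bis(methoxymethoxy)-5-(3-methylbut-2-enyl)phenyl]-3,5,7-tris(methoxymethoxy)-8-(2-methylbut-3-en-2-yl)-4H-chromen-4-one | C=CC(C)(C)c1c(OCOC)cc(OCOC)c2c(=O)c(OCOC)c(-c3cc(OCOC)c(OCOC)c(CC=C(C)C)c3)oc12
F5 | step 2 | 1-[4-(3-methylbut-2-enyloxy)-2,6-bis(trimethylsilyloxy)phenyl]ethanone | CC(=O)c1c(O[Si](C)(C)C)cc(OCC=C(C)C)cc1O[Si](C)(C)C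
F6 | step 2 | 1-[3-(2-methylbut-3-en-2-yl)-2,4,6-tris(trimethylsilyloxy)phenyl]ethanone | CC(=O)c1c(O[Si](C)(C)C)cc(O[Si](C)(C)C)c(C(C)(C)C=C)c1O[Si](C)(C)C
F7 | step 7 | ethyl 3,5,7-tris(methoxymethoxy)-8-(2-methylbut-3-en-2-yl)-4-oxo-4H-chromene-2-carboxylate | CCOC(=O)c1oc2c(C(C)(C)C=C)c(OCOC)cc(OCOC)c2c(=O)c1OCOC
F8 | step 7 | 2-(hydroxymethyl)-3,5,7-tris(methoxymethoxy)-8-(2-methylbut-3-en-2-yl)-4H-chromen-4-one | OCc1oc2c(C(C)(C)C=C)c(OCOC)cc(OCOC)c2c(=O)c1OCOC
F9 | step 7 | 3,5,7-tris(methoxymethoxy)-8-(2-methylbut-3-en-2-yl)-4-oxo-4H-chromene-2-carbaldehyde | O=Cc1oc2c(C(C)(C)C=C)c(OCOC)cc(OCOC)c2c(=O)c1OCOC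
F10 | step 11 | lithium 4-(3-methylbut-2-enyl)furan-3-olate | [Li+].[O-]c1cocc1CC=C(C)C
F11 | step 15 | 2-[5-(3-methylbut-2-enyl)-4-(triisopropylsilyloxy)-3-(trimethylsilyloxy)phenyl]-8-(2-methylbut-3-en-2-yl)-3,5,7-tris(trimethylsilyloxy)-4H-chromen-4-one | C=CC(C)(C)c1c(O[Si](C)(C)C)cc(O[Si](C)(C)C)c2c(=O)c(O[Si](C)(C)C)c(-c3cc(O[Si](C)(C)C)c(O[Si](C(C)C)(C(C)C)C(C)C)c(CC=C(C)C)c3)oc12
A1 | alternative 1 | 3,5-bis(methoxymethoxy)-2-(2-methylbut-3-en-2-yl)phenol | C=CC(C)(C)c1c(O)cc(OCOC)cc1OCOC
A2 | alternative 1 | 1-[2-(tert-butoxycarbonyloxy)-4,6-bis(methoxymethoxy)phenyl]ethanone | CC(=O)c1c(OC(=O)OC(C)(C)C)cc(OCOC)cc1OCOC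
A3 | alternative 2 | 2-(2-methylbut-3-en-2-yl)-3-(triisopropylsilyloxy)-5-[2-(trimethylsilyl)ethoxy]phenol | C=CC(C)(C)c1c(O)cc(OCC[Si](C)(C)C)cc1O[Si](C(C)C)(C(C)C)C(C)C
A4 | alternative 2 | 3-[2-(trimethylsilyl)ethoxy]cyclobut-2-en-1-one | C[Si](C)(C)CCOC1=CC(=O)C1
A5 | alternative 2 | [(3,3-dimethylpent-4-en-1-yn-1-yl)oxy]triisopropylsilane | C=CC(C)(C)C#CO[Si](C(C)C)(C(C)C)C(C)C
A6 | alternative 3 | (2Z)-3-[3,4-bis(methoxymethoxy)-5-(3-methylbut-2-enyl)phenyl]-1-[2-hydroxy-4,6-bis(methoxymethoxy)-3-(2-methylbut-3-en-2-yl)phenyl]-2-(methoxymethoxy)prop-2-en-1-one | C=CC(C)(C)c1c(O)c(C(=O)/C(OCOC)=C/c2cc(OCOC)c(OCOC)c(CC=C(C)C)c2)c(OCOC)cc1OCOC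
A7 | alternative 3 | 3,5-bis(methoxymethoxy)-2-(2-methylbut-3-en-2-yl)-6-(trimethylsilyl)phenyl trifluoromethanesulfonate | C=CC(C)(C)c1c(OS(=O)(=O)C(F)(F)F)c([Si](C)(C)C)c(OCOC)cc1OCOC
A8 | alternative 3 | (2Z)-3-[3,4-bis(methoxymethoxy)-5-(3-methylbut-2-enyl)phenyl]-2-(methoxymethoxy)prop-2-enoic acid | OC(=O)/C(OCOC)=C/c1cc(OCOC)c(OCOC)c(CC=C(C)C)c1
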